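At 40 min I have to read the flask called midnight, followed so far to 30.0 min, with the summer run beside it.

| flask | solid substrate | enzyme | impurity | remark | time |
|---|---|---|---|---|---|
| midnight | 20 mM | 4 µM | 1 µM | the very flask that is asked about, followed so far |  |
| summer | 10 mM | 4 µM | 1 µM | run made earlier |  |
| flask | 20 mM | 4.0 µM | 1.0 µM |  | 40 min |

| run | time / min | product / % |
|---|---|---|
| midnight | 5.00 | 16.6 |
| midnight | 10.0 | 25.6 |
| midnight | 15.0 | 29.3 |
| midnight | 20.0 | 30.4 |
| midnight | 25.0 | 30.1 |
| midnight | 30.0 | 31.6 |
| summer | 2.00 | 16.1 |
| summer | 6.00 | 38.6 |
| summer | 12.0 | 54.7 |
| summer | 15.0 | 58.9 |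
| summer | 25.0 | 60.6 |
| summer | 30.0 | 60.5 |
| summer | 40.0 | 60.5 |

(each reading ± 0.5 percentage points)

- maple: change nothing and wait 20 min more
- alder: at 40 min take out 90 % of the product then present, then wait 20 min
- elm: at 40 min add enzyme, 50.0 % of the amount charged, then wait 20 min

- product, in percent of the solid substrate first charged, at 40 min
- what to do for the largest gain in product; "none" if nothing gains more than 2 percentage points (maple / alder / elm / none)
- product present, with what was taken out counted in, in percent of the solid substrate first charged, after maple
- product present, with what was taken out counted in, in percent of the solid substrate first charged, after alder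

- solid substrate is a solid; its amount is given per volume of the solution
- product taken out counts as made
- at the start none of the solid substrate is in solution
- additions bring no volume worth counting

The summer run stops at a reading of 60.5 % of its 10 mM, which is 6.05 mM of product; I call this the ceiling, the [product] at which the readings stop rising. Put back into midnight, which holds twice the solid substrate and the same enzyme, the ceiling gives 30.2 %, and the last readings there are 30.4 %, 30.1 % and 31.6 %. More solid substrate did not lift the stop, so I read the ceiling as the total turnover of the enzyme charge. I therefore commit to 30.2 % now, the same after maple and alder, and 15 percentage points more from elm, whose added enzyme raises the ceiling in step.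

The forecast says 30.4 %, 30.4 % after maple, 30.6 % after alder, and elm as the best choice, worth about 7 points, since the shape fits “enzyme being killed at a rate proportional to product”. We part on the size of the gain from elm.

The flask gives 31.2 %, then 31.2 % after maple and 31.3 % after alder. The best choice is elm, which brings 38 points, more than my 15 points.

    starting material + enzyme → product + enzyme, rate k1*[starting material]*[enzyme]/(1 + ([starting material]/Km1) + ([product]/Kp1)) (46.0 mM, 0.290 mM, k = 95000 M⁻¹ s⁻¹)
    enzyme → spent catalyst A (k = 0.00440 s⁻¹)
    solid substrate ⇌ starting material, rate k3*(cs3 - [starting material]) while solid is left; crystals form when [starting material] > cs3 (solubility = 10.0 mM, k = 0.00170 s⁻¹)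
    enzyme + impurity → spent catalyst B (k = 7.50 × 10⁵ M⁻¹ s⁻¹)

In this flask the half-life of enzyme by its loss to spent catalyst A alone is 2.6 min, shorter than the 8.96 min by which half of the dissolving up to 40 min is done. At 40.0 min enzyme stands at 0 % of its charge, and starting material at 48.0 % of the solid substrate charged. The product of this flask comes to 6.25 mM, against the ceiling of 6.05 mM. For a neighbour flask, the same flask with 8.0 mM of solid substrate, the ceiling gives 75.6 %, and that neighbour flask itself gives 71.5 %.

All runs stem from a simulated flask from invented constants.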